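## Retrosynthetic overview

- **Enabling feature (C1 = carboxyl carbon, C22 = benzylic CH2):** the unbranched, heteroatom-free run of eighteen CH2 groups C5–C22 between alkene carbon C4 and the ipso carbon of the benzene ring. Cut at C16–C17, it gives two unstabilised primary radicals. One sits 12 CH2 from the C3=C4 alkene and the other 6 CH2 from the ring, too far for any 5- or 6-membered cyclisation.
- **Key disconnection C16–C17:** mixed Kolbe electrolysis of a C17 "head" ω-acid (C1 kept as silyl-protected CH2OH) with 7-(4-pivaloyloxyphenyl)heptanoic acid. Both activating groups leave as CO2, so nothing has to be removed at the junction.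
- **Head acid:** C5–C6 comes from a Cu-catalysed allyl bromide/Grignard coupling (C12 unit from 12-bromododecanol). The E-C3=C4 bond comes from a stabilised Wittig reaction, and C2 is bought with methyl (S)-3-hydroxy-2-methylpropanoate.
- **Tail acid:** Sonogashira coupling of 4-iodophenyl pivalate with hept-6-ynoic acid, then hydrogenation, done before any alkene that must survive is present.
- **End game:** desilylation, oxidation of C1 from CH2OH to CO2H, then pivalate cleavage. No ring is formed in the route; the benzene ring is bought.

Key step: step 12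

Assumption: the SMILES is read as (2R,3E), and every compound marked starting material in the list is taken as commercially available.

## Route

Step 1
Reactants: 1 methyl (S)-3-hydroxy-2-methylpropanoate
Product: 2 methyl (S)-3-(tert-butyldiphenylsilyloxy)-2-methylpropanoate
Conditions: TBDPSCl, imidazole, DMF, 0 °C → rt
Reagents that add atoms: tert-butyldiphenylsilyl chloride, CC(C)(C)[Si](Cl)(c1ccccc1)c1ccccc1
Why: Imidazole-promoted silylation of the only hydroxyl group leaves the purchased stereocentre (future C2) untouched, and TBDPS is chosen because it should outlast DIBAL-H, Grignard, Jones and anodic conditions.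

Step 2
Reactants: 2 methyl (S)-3-(tert-butyldiphenylsilyloxy)-2-methylpropanoate
Product: 3 (S)-3-(tert-butyldiphenylsilyloxy)-2-methylpropanal
Conditions: DIBAL-H (1.05 equiv), CH2Cl2, −78 °C; MeOH, aq. Rochelle salt
Reagents that add atoms: none
Why: Partial DIBAL-H reduction stops at the aluminium hemiacetal, which is stable at −78 °C and collapses to the aldehyde only on quench, so the α-stereocentre should be kept if 3 is used at once.

Step 3
Reactants: 3 (S)-3-(tert-butyldiphenylsilyloxy)-2-methylpropanal; 4 ethyl 2-(triphenylphosphoranylidene)propanoate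
Product: 5 ethyl (2E,4R)-5-(tert-butyldiphenylsilyloxy)-2,4-dimethylpent-2-enoate
Conditions: CH2Cl2, rt → 40 °C
Reagents that add atoms: none
Why: Wittig olefination with a stabilised α-methyl ylide places the ester trans to the branched chain and so sets the E geometry of the future C3=C4 bond, under neutral conditions that should not epimerise 3.

Step 4
Reactants: 5 ethyl (2E,4R)-5-(tert-butyldiphenylsilyloxy)-2,4-dimethylpent-2-enoate
Product: 6 (2E,4R)-5-(tert-butyldiphenylsilyloxy)-2,4-dimethylpent-2-en-1-ol
Conditions: DIBAL-H (2.5 equiv), CH2Cl2, −78 → 0 °C; aq. Rochelle salt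
Reagents that add atoms: none
Why: 1,2-Reduction of the enoate with excess DIBAL-H gives the allylic alcohol without touching the alkene geometry or the silyl ether.

Step 5
Reactants: 6 (2E,4R)-5-(tert-butyldiphenylsilyloxy)-2,4-dimethylpent-2-en-1-ol
Product: 7 (2E,4R)-1-bromo-5-(tert-butyldiphenylsilyloxy)-2,4-dimethylpent-2-ene
Conditions: CBr4, PPh3, CH2Cl2, 0 °C
Reagents that add atoms: carbon tetrabromide, BrC(Br)(Br)Br
Why: The Appel reaction displaces the activated primary allylic oxygen by SN2 under nearly neutral conditions, so neither allylic transposition nor E/Z scrambling is expected.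

Step 6
Reactants: 8 12-bromododecan-1-ol
Product: 9 (12-bromododecyloxy)(tert-butyl)dimethylsilane
Conditions: TBSCl, imidazole, CH2Cl2, rt
Reagents that add atoms: tert-butyldimethylsilyl chloride, CC(C)(C)[Si](C)(C)Cl
Why: Standard silylation masks the hydroxyl proton for Grignard formation with a group far more acid-labile than TBDPS.

Step 7
Reactants: 9 (12-bromododecyloxy)(tert-butyl)dimethylsilane; 7 (2E,4R)-1-bromo-5-(tert-butyldiphenylsilyloxy)-2,4-dimethylpent-2-ene
Product: 11 (2R,3E)-1-(tert-butyldiphenylsilyloxy)-17-(tert-butyldimethylsilyloxy)-2,4-dimethylheptadec-3-ene, via Grignard reagent 10 (not isolated)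
Conditions: 9, Mg, THF, 45 °C; then 7, Li2CuCl4 (5 mol %), THF, −78 → 0 °C
Reagents that add atoms: none
Why: In this Kochi-type copper-catalysed Grignard/allylic bromide cross-coupling the alkylcopper species should attack the unhindered primary α-carbon rather than the γ-carbon flanked by the stereocentre, forming C5–C6 with retention of the E geometry.

Step 8
Reactants: 11 (2R,3E)-1-(tert-butyldiphenylsilyloxy)-17-(tert-butyldimethylsilyloxy)-2,4-dimethylheptadec-3-ene
Product: 14 (14E,16R)-17-(tert-butyldiphenylsilyloxy)-14,16-dimethylheptadec-14-enoic acid, via primary alcohol 12 (not isolated), via aldehyde 13 (not isolated)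
Conditions: CrO3, H2SO4, H2O (Jones reagent), acetone, 0 °C → rt
Reagents that add atoms: water, O
Why: In this Jones oxidation the aqueous acid cleaves the primary TBS ether, which is much more acid-labile than TBDPS, and chromic acid then carries the freed alcohol through the aldehyde hydrate to the acid, an isolated alkene being inert at this temperature.

Step 9
Reactants: 15 4-iodophenol
Product: 16 4-iodophenyl pivalate
Conditions: PivCl, Et3N, DMAP (cat.), CH2Cl2, 0 °C → rt
Reagents that add atoms: pivaloyl chloride, CC(C)(C)C(=O)Cl
Why: O-Acylation turns the easily oxidised phenol into an electron-poorer aryl ester that is also sterically shielded against methanolysis.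

Step 10
Reactants: 16 4-iodophenyl pivalate; 17 hept-6-ynoic acid
Product: 18 7-[4-(pivaloyloxy)phenyl]hept-6-ynoic acid
Conditions: PdCl2(PPh3)2 (2 mol %), CuI (4 mol %), Et3N, THF, rt; acidic work-up
Reagents that add atoms: none
Why: Sonogashira coupling of an aryl iodide runs at room temperature; the tertiary amine does not cleave the hindered aryl ester, and the acid travels as its ammonium salt.

Step 11
Reactants: 18 7-[4-(pivaloyloxy)phenyl]hept-6-ynoic acid
Product: 19 7-[4-(pivaloyloxy)phenyl]heptanoic acid
Conditions: H2 (1 atm), 10 % Pd/C, EtOAc, rt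
Reagents that add atoms: none
Why: Heterogeneous catalytic hydrogenation saturates the alkyne fully, at a stage where no alkene of the target is present.

Step 12
Reactants: 14 (14E,16R)-17-(tert-butyldiphenylsilyloxy)-14,16-dimethylheptadec-14-enoic acid; 19 7-[4-(pivaloyloxy)phenyl]heptanoic acid
Product: 20 4-[(19E,21R)-22-(tert-butyldiphenylsilyloxy)-19,21-dimethyldocos-19-en-1-yl]phenyl pivalate
Conditions: undivided cell, smooth Pt anode/Pt cathode, 14 (1 equiv), 19 (5 equiv), KOH (0.1 equiv per acid), MeOH (a little DMF if needed for solubility), 40 °C, ca. 0.2 A cm−2, ca. 1.3 F per mol of total acid, stopped before the solution turns alkaline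
Reagents that add atoms: none
Why: Mixed Kolbe electrolysis: the carboxylates of 14 and 19, adsorbed on the platinum anode, each lose one electron and then CO2, and the two unstabilised primary radicals (at C16 and at C17) recombine in the radical-rich layer at the electrode to give the C16–C17 bond, while the acid protons are reduced to H2 at the cathode. The closest known reaction type is the anodic cross-coupling of two different alkanoic acids, long used for long-chain fatty acids, half-esters and alkenoic acids, including substrates with isolated trisubstituted alkenes and unactivated arenes. No ring is closed and no stereocentre is formed; C2 lies fourteen bonds from the radical centre and has no acidic hydrogen at the alcohol oxidation level, and the C3=C4 geometry is safe because the radical is never allylic. The first selectivity needed is cross- over self-coupling, which is statistical and is therefore pushed by a fivefold excess of the cheap three-step acid 19; the three possible coupling products differ in their number of silyl ether and aryl ester groups and should separate on silica. The second is the one-electron (radical) over the two-electron (cation) path, secured by unbranched primary radicals without an α-donor, smooth platinum, high current density and a weakly acidic, only partly neutralised methanol. The third is oxidation of carboxylate only, secured by masking the phenol as an electron-poor pivalate, by keeping C1 as a silyl ether so that the α-branched allylic acid (which would give a cation) is absent, and by the 12- and 6-CH2 spacers that rule out 5-exo or 6-exo attack on the alkene or the ring.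

Step 13
Reactants: 20 4-[(19E,21R)-22-(tert-butyldiphenylsilyloxy)-19,21-dimethyldocos-19-en-1-yl]phenyl pivalate
Product: 21 4-[(19E,21R)-22-hydroxy-19,21-dimethyldocos-19-en-1-yl]phenyl pivalate
Conditions: TBAF (1.5 equiv), AcOH (1.5 equiv), THF, rt
Reagents that add atoms: none
Why: Fluoride-driven desilylation is buffered with acetic acid so that basic fluoride does not cleave the aryl pivalate.

Step 14
Reactants: 21 4-[(19E,21R)-22-hydroxy-19,21-dimethyldocos-19-en-1-yl]phenyl pivalate
Product: 23 (2R,3E)-2,4-dimethyl-22-[4-(pivaloyloxy)phenyl]docos-3-enoic acid, via aldehyde 22 (not isolated)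
Conditions: TEMPO (0.2 equiv), PhI(OAc)2 (2.5 equiv), CH2Cl2–H2O 2:1, 0 °C → rt
Reagents that add atoms: water, O
Why: In the TEMPO/PhI(OAc)2 oxoammonium oxidation the aldehyde is hydrated and oxidised further as fast as it forms in a weakly acidic medium, so C2 should not epimerise and the alkene should not move, while the still masked phenol cannot be dearomatised by iodine(III).

Step 15
Reactants: 23 (2R,3E)-2,4-dimethyl-22-[4-(pivaloyloxy)phenyl]docos-3-enoic acid
Product: 24 (2R,3E)-22-(4-hydroxyphenyl)-2,4-dimethyldocos-3-enoic acid (elenic acid)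
Conditions: LiOH (5 equiv), THF–H2O 3:1, argon, 0 °C → rt; cold 1 M HCl to pH 3–4
Reagents that add atoms: none
Why: Saponification cleaves the aryl ester while C1 is present as a carboxylate whose α-hydrogen hydroxide cannot remove, so C2 and the β,γ-position of the alkene are kept, and cold mild acidification avoids γ-lactonisation.

## Compound list

| No. | Name | SMILES | Role |
|---|---|---|---|
| 1 | methyl (S)-3-hydroxy-2-methylpropanoate | COC(=O)[C@@H](C)CO | starting material |
| 2 | methyl (S)-3-(tert-butyldiphenylsilyloxy)-2-methylpropanoate | COC(=O)[C@@H](C)CO[Si](c1ccccc1)(c1ccccc1)C(C)(C)C | intermediate |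
| 3 | (S)-3-(tert-butyldiphenylsilyloxy)-2-methylpropanal | O=C[C@@H](C)CO[Si](c1ccccc1)(c1ccccc1)C(C)(C)C | intermediate |
| 4 | ethyl 2-(triphenylphosphoranylidene)propanoate | CCOC(=O)C(C)=P(c1ccccc1)(c1ccccc1)c1ccccc1 | starting material |
| 5 | ethyl (2E,4R)-5-(tert-butyldiphenylsilyloxy)-2,4-dimethylpent-2-enoate | C/C(=C\[C@@H](C)CO[Si](c1ccccc1)(c1ccccc1)C(C)(C)C)C(=O)OCC | intermediate |
| 6 | (2E,4R)-5-(tert-butyldiphenylsilyloxy)-2,4-dimethylpent-2-en-1-ol | C/C(=C\[C@@H](C)CO[Si](c1ccccc1)(c1ccccc1)C(C)(C)C)CO | intermediate |
| 7 | (2E,4R)-1-bromo-5-(tert-butyldiphenylsilyloxy)-2,4-dimethylpent-2-ene | C/C(=C\[C@@H](C)CO[Si](c1ccccc1)(c1ccccc1)C(C)(C)C)CBr | intermediate |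
| 8 | 12-bromododecan-1-ol | OCCCCCCCCCCCCBr | starting material |
| 9 | (12-bromododecyloxy)(tert-butyl)dimethylsilane | CC(C)(C)[Si](C)(C)OCCCCCCCCCCCCBr | intermediate |
| 10 | 12-(tert-butyldimethylsilyloxy)dodecylmagnesium bromide | CC(C)(C)[Si](C)(C)OCCCCCCCCCCCC[Mg]Br | intermediate |
| 11 | (2R,3E)-1-(tert-butyldiphenylsilyloxy)-17-(tert-butyldimethylsilyloxy)-2,4-dimethylheptadec-3-ene | C/C(=C\[C@@H](C)CO[Si](c1ccccc1)(c1ccccc1)C(C)(C)C)CCCCCCCCCCCCCO[Si](C)(C)C(C)(C)C | intermediate |
| 12 | (14E,16R)-17-(tert-butyldiphenylsilyloxy)-14,16-dimethylheptadec-14-en-1-ol | C/C(=C\[C@@H](C)CO[Si](c1ccccc1)(c1ccccc1)C(C)(C)C)CCCCCCCCCCCCCO | intermediate |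
| 13 | (14E,16R)-17-(tert-butyldiphenylsilyloxy)-14,16-dimethylheptadec-14-enal | C/C(=C\[C@@H](C)CO[Si](c1ccccc1)(c1ccccc1)C(C)(C)C)CCCCCCCCCCCCC=O | intermediate |
| 14 | (14E,16R)-17-(tert-butyldiphenylsilyloxy)-14,16-dimethylheptadec-14-enoic acid | C/C(=C\[C@@H](C)CO[Si](c1ccccc1)(c1ccccc1)C(C)(C)C)CCCCCCCCCCCCC(=O)O | intermediate |
| 15 | 4-iodophenol | Oc1ccc(I)cc1 | starting material |
| 16 | 4-iodophenyl pivalate | CC(C)(C)C(=O)Oc1ccc(I)cc1 | intermediate |
| 17 | hept-6-ynoic acid | C#CCCCCC(=O)O | starting material |
| 18 | 7-[4-(pivaloyloxy)phenyl]hept-6-ynoic acid | CC(C)(C)C(=O)Oc1ccc(C#CCCCCC(=O)O)cc1 | intermediate |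
| 19 | 7-[4-(pivaloyloxy)phenyl]heptanoic acid | CC(C)(C)C(=O)Oc1ccc(CCCCCCC(=O)O)cc1 | intermediate |
| 20 | 4-[(19E,21R)-22-(tert-butyldiphenylsilyloxy)-19,21-dimethyldocos-19-en-1-yl]phenyl pivalate | C/C(=C\[C@@H](C)CO[Si](c1ccccc1)(c1ccccc1)C(C)(C)C)CCCCCCCCCCCCCCCCCCc1ccc(OC(=O)C(C)(C)C)cc1 | intermediate |
| 21 | 4-[(19E,21R)-22-hydroxy-19,21-dimethyldocos-19-en-1-yl]phenyl pivalate | C/C(=C\[C@@H](C)CO)CCCCCCCCCCCCCCCCCCc1ccc(OC(=O)C(C)(C)C)cc1 | intermediate |
| 22 | 4-[(19E,21R)-19,21-dimethyl-22-oxodocos-19-en-1-yl]phenyl pivalate | C/C(=C\[C@@H](C)C=O)CCCCCCCCCCCCCCCCCCc1ccc(OC(=O)C(C)(C)C)cc1 | intermediate |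
| 23 | (2R,3E)-2,4-dimethyl-22-[4-(pivaloyloxy)phenyl]docos-3-enoic acid | C/C(=C\[C@@H](C)C(=O)O)CCCCCCCCCCCCCCCCCCc1ccc(OC(=O)C(C)(C)C)cc1 | intermediate |
| 24 | (2R,3E)-22-(4-hydroxyphenyl)-2,4-dimethyldocos-3-enoic acid (elenic acid) | C/C(=C\[C@@H](C)C(=O)O)CCCCCCCCCCCCCCCCCCc1ccc(O)cc1 | target |

## Step count and risks

Total step count: 15.
Longest linear sequence: 11 steps (1–5, 7, 8, 12–15).

**Step 12 (mixed Kolbe electrolysis).**
- What may go wrong: the acyloxyarene or the alkene is oxidised at the anode in competition with the carboxylates. The primary radicals may also be oxidised further to cations, the anode may be coated by waxy products, and the head acid may be lost to self-coupling.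
- The fallback sets out from 14 and 19 and moves the union from the anode to the cathode.
- Each acid is condensed with N-hydroxyphthalimide (DIC, DMAP cat., CH2Cl2). This gives the N-hydroxyphthalimide ester of the head acid F1 and the N-hydroxyphthalimide ester of the tail acid F2.
- The two esters are joined by nickel-electrocatalytic reductive doubly decarboxylative coupling. Conditions: NiCl2·6H2O, a terpyridine-type ligand, AgNO3-modified carbon cathode, Mg sacrificial anode, NMP, rt, F2 in threefold excess.
- At these potentials neither the arene nor the alkene is touched. The fallback comes back to the route at 20.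

**Step 7 (copper-catalysed allylic coupling).**
- What may go wrong: attack at the γ-carbon with allylic transposition, erosion of the E geometry through allylcopper isomerisation, and Wurtz-type self-coupling of either partner.
- The fallback sets out from 7 and 9 and inverts the polarity at C5.
- Bromide 7 is treated with PhSO2Na in DMF to give the allylic phenyl sulfone F3.
- The lithio anion of F3 (n-BuLi, THF–DMPU, −78 °C) is alkylated with 9, now used as the electrophile, to give the C5-alkylated sulfone F4.
- Palladium-catalysed reductive desulfonylation (LiBHEt3, PdCl2(dppp) cat., THF, 0 °C), which keeps the position and geometry of the alkene, comes back to the route at 11.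

**Step 14 (oxidation of C1).**
- What may go wrong: the transient α-branched β,γ-unsaturated aldehyde enolises, with epimerisation at C2 or drift of the alkene into conjugation.
- The fallback does not look for a gentler oxidant. It repairs the stereocentre with a covalent auxiliary and sets out from 23 of eroded purity.
- The acid is activated as a mixed anhydride (PivCl, Et3N, THF, −20 °C) and treated with (S)-4-benzyloxazolidin-2-one and LiCl. This gives the N-acyl oxazolidinone F5.
- The C2 epimer of F5 is a diastereomer and the conjugated isomer is a constitutional isomer, so both should be removable by chromatography.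
- LiOH/H2O2 (THF–H2O, 0 °C, Na2SO3 quench before acidification) then cleaves the auxiliary and the aryl pivalate in one operation without epimerisation. The fallback comes back at 24, so step 15 is no longer needed.

Further compounds
F1 | step 12 | 1,3-dioxoisoindolin-2-yl (14E,16R)-17-(tert-butyldiphenylsilyloxy)-14,16-dimethylheptadec-14-enoate | C/C(=C\[C@@H](C)CO[Si](c1ccccc1)(c1ccccc1)C(C)(C)C)CCCCCCCCCCCCC(=O)ON1C(=O)c2ccccc2C1=O
F2 | step 12 | 1,3-dioxoisoindolin-2-yl 7-[4-(pivaloyloxy)phenyl]heptanoate | CC(C)(C)C(=O)Oc1ccc(CCCCCCC(=O)ON2C(=O)c3ccccc3C2=O)cc1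
F3 | step 7 | (2E,4R)-5-(tert-butyldiphenylsilyloxy)-2,4-dimethylpent-2-en-1-yl phenyl sulfone | C/C(=C\[C@@H](C)CO[Si](c1ccccc1)(c1ccccc1)C(C)(C)C)CS(=O)(=O)c1ccccc1
F4 | step 7 | (2R,3E)-1-(tert-butyldiphenylsilyloxy)-17-(tert-butyldimethylsilyloxy)-2,4-dimethyl-5-(phenylsulfonyl)heptadec-3-ene (both epimers at C5) | C/C(=C\[C@@H](C)CO[Si](c1ccccc1)(c1ccccc1)C(C)(C)C)C(CCCCCCCCCCCCO[Si](C)(C)C(C)(C)C)S(=O)(=O)c1ccccc1
F5 | step 14 | (S)-4-benzyl-3-[(2R,3E)-2,4-dimethyl-22-(4-pivaloyloxyphenyl)docos-3-enoyl]oxazolidin-2-one | C/C(=C\[C@@H](C)C(=O)N1[C@@H](Cc2ccccc2)COC1=O)CCCCCCCCCCCCCCCCCCc1ccc(OC(=O)C(C)(C)C)cc1
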